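**Retrosynthetic overview**
1. Only one ring–CH2 bond is cut. The bridge carbon is carried in as the ring CH3 of C‑methyl acetylfilicinic acid. It is joined to the free ring CH of butyrylfilicinic acid by a one‑electron (SET/HAT) C–H/C–H cross‑dehydrogenative coupling, so no C1 reagent is needed and no AA/AB/BB mixture can arise.
2. Each acyl trione comes from its parent trione and an acid chloride (O‑acylation, then O→C acyl shift).
3. Filicinic acid and methylfilicinic acid both come from one tetrasubstituted silyl enol ether of 3‑methylbutan‑2‑one. It reacts with malonyl or methylmalonyl dichloride in an Effenberger double C‑acylation that sets the quaternary carbon first.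
4. Ring order: the two carbocycles are built in parallel (steps 2 and 3), acylated (steps 4 and 5) and joined last (step 6).

Assumption: the target (albaspidin AB) has no stereocentre and is achiral, so no stereocontrol is needed. Enol tautomers are drawn as in the given SMILES.

**Step 1**
Reactants: 1 3‑methylbutan‑2‑one
Product: 2 2‑methyl‑3‑(trimethylsilyloxy)but‑2‑ene
Conditions: TMSCl, NaI, Et3N, MeCN, 23→40 °C; pentane extraction, distillation
Reagents that add atoms: chlorotrimethylsilane, C[Si](C)(C)Cl
Why: Silyl enol ether formation under equilibrating Me3SiI/Et3N conditions favours the tetrasubstituted isomer, which places the first C‑acylation of steps 2 and 3 on the future CMe2 carbon; no stereocentre is formed.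

**Step 2**
Reactants: 2 2‑methyl‑3‑(trimethylsilyloxy)but‑2‑ene + 3 malonyl dichloride
Product: 5 filicinic acid (3,5‑dihydroxy‑4,4‑dimethylcyclohexa‑2,5‑dien‑1‑one), via keto acid chloride 4 (not isolated)
Conditions: Et2O, −20→23 °C, 24 h; then KOH, BnEt3NCl (cat.), H2O; HCl to pH 2
Reagents that add atoms: none
Why: In this Effenberger cyclisation (double C‑acylation of an enol ether, α then α′) the enol ether is acylated at its tertiary carbon to give 4, whose quaternary centre blocks pyrone aromatisation, the methyl ketone enol then closes the six‑membered ring on the acid chloride/acylketene, and the hydroxide wash cleaves O‑acylated by‑products; no stereocentre is formed.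

**Step 3**
Reactants: 2 2‑methyl‑3‑(trimethylsilyloxy)but‑2‑ene + 6 methylmalonyl dichloride
Product: 8 methylfilicinic acid (3,5‑dihydroxy‑2,4,4‑trimethylcyclohexa‑2,5‑dien‑1‑one), via methyl keto acid chloride 7 (not isolated)
Conditions: Et2O, −20→23 °C, 36 h; then KOH, BnEt3NCl (cat.), H2O; HCl to pH 2
Reagents that add atoms: none
Why: The same Effenberger cyclisation puts the malonyl CH3 on the ring carbon next to a CMe2‑flanking carbonyl, and the labile stereocentre of racemic 7 disappears on enolisation of 8.

**Step 4**
Reactants: 5 filicinic acid + 9 butanoyl chloride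
Product: 11 butyrylfilicinic acid (2‑butanoyl‑3,5‑dihydroxy‑6,6‑dimethylcyclohexa‑2,4‑dien‑1‑one), via enol butanoate 10 (not isolated)
Conditions: 9 (1.0 equiv), Et3N (2.2 equiv), CH2Cl2, 0 °C; then DMAP (20 mol %), 23 °C; 1 M HCl work‑up
Reagents that add atoms: none
Why: O‑acylation followed by DMAP‑catalysed O→C acyl migration (Fries‑type rearrangement of 1,3‑dione enol esters) ends at the chelated, most acidic 2‑acyl trione, and one equivalent of 9 limits the reaction to one of the two equivalent ring CH positions.

**Step 5**
Reactants: 8 methylfilicinic acid + 12 acetyl chloride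
Product: 14 2‑acetyl‑3,5‑dihydroxy‑4,6,6‑trimethylcyclohexa‑2,4‑dien‑1‑one, via enol acetate 13 (not isolated)
Conditions: 12 (1.05 equiv), Et3N (2.2 equiv), CH2Cl2, 0 °C; then DMAP (20 mol %), 23 °C; 1 M HCl work‑up
Reagents that add atoms: none
Why: The same O‑acylation/O→C acyl shift applies, and because the transfer is reversible it delivers acetyl to the only unsubstituted ring carbon, since acylation at the CH3‑bearing carbon would give a non‑enolisable, readily cleaved triketone.

**Step 6 (key step)**
Reactants: 14 2‑acetyl‑3,5‑dihydroxy‑4,6,6‑trimethylcyclohexa‑2,4‑dien‑1‑one + 11 butyrylfilicinic acid (1.5 equiv)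
Product: 17 albaspidin AB (target), via tricarbonylmethyl radical 15 (not isolated), via exocyclic methide 16 (not isolated)
Conditions: Ag2O (1.1 equiv, in portions), TEMPO (30 mol %), PhMe, 23 °C, Ar, dark; dilute HCl work‑up
Reagents that add atoms: none
Why: Proposed new method: this is a radical cross‑dehydrogenative coupling in which Ag(I) oxidises the enolate of the fully C‑substituted, hence more easily oxidised, 14 by one electron to the delocalised radical 15, TEMPO abstracts H• from its CH3 group to give methide 16 (TEMPO–H is re‑oxidised by Ag2O), and the free ring CH of 11 (as Ag enolate, or as its own one‑electron‑oxidised radical with TEMPO–H returning H•) bonds to the CH2 terminus, so only the cross product can form because 14 has no free ring CH and 11 has no CH3; the closest known reaction types are the TEMPO/Ag2O radical dehydrogenation of C‑methyl acylfilicinic acids with in situ trapping of the methide and the peroxide/Fe‑ or Cu‑mediated cross‑dehydrogenative coupling of benzylic C–H bonds with 1,3‑dicarbonyl compounds; no stereocentre is formed.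

**Compound list**
1 | 3‑methylbutan‑2‑one | CC(C)C(C)=O | starting material
2 | 2‑methyl‑3‑(trimethylsilyloxy)but‑2‑ene | CC(C)=C(C)O[Si](C)(C)C | intermediate
3 | malonyl dichloride | O=C(Cl)CC(=O)Cl | starting material
4 | 4,4‑dimethyl‑3,5‑dioxohexanoyl chloride | CC(=O)C(C)(C)C(=O)CC(=O)Cl | intermediate
5 | filicinic acid | CC1(C)C(O)=CC(=O)C=C1O | intermediate
6 | methylmalonyl dichloride | CC(C(=O)Cl)C(=O)Cl | starting material
7 | 2,4,4‑trimethyl‑3,5‑dioxohexanoyl chloride (racemic, labile) | CC(=O)C(C)(C)C(=O)C(C)C(=O)Cl | intermediate
8 | methylfilicinic acid | CC1=C(O)C(C)(C)C(O)=CC1=O | intermediate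
9 | butanoyl chloride | CCCC(=O)Cl | starting material
10 | filicinic acid enol butanoate | CCCC(=O)OC1=CC(=O)C(C)(C)C(O)=C1 | intermediate
11 | butyrylfilicinic acid | CCCC(=O)C1=C(O)C=C(O)C(C)(C)C1=O | intermediate
12 | acetyl chloride | CC(=O)Cl | starting material
13 | methylfilicinic acid enol acetate | CC(=O)OC1=CC(=O)C(C)(C)C(O)=C1C | intermediate
14 | 2‑acetyl‑3,5‑dihydroxy‑4,6,6‑trimethylcyclohexa‑2,4‑dien‑1‑one | CC1=C(O)C(C)(C)C(=O)C(C(C)=O)=C1O | intermediate
15 | ring‑carbon (tricarbonylmethyl) radical of 14 | C[C]1C(=O)C(C)(C)C(=O)C(C(C)=O)=C1O | intermediate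
16 | 2‑acetyl‑3‑hydroxy‑6,6‑dimethyl‑4‑methylidenecyclohex‑2‑ene‑1,5‑dione | C=C1C(=O)C(C)(C)C(=O)C(C(C)=O)=C1O | intermediate
17 | albaspidin AB (achiral) | CCCC(=O)C1=C(O)C(CC2=C(O)C(C)(C)C(=O)C(C(C)=O)=C2O)=C(O)C(C)(C)C1=O | target

**Totals**
Total steps: 6. Longest linear sequence: 4 (steps 1→2→4→6 or 1→3→5→6).

**Steps most likely to fail**

Step 6 is the riskiest. Compound 11 may itself be oxidised. The doubly activated bridge CH2 of 17 may be oxidised further. Methide 16 may dimerise. Long contact with the basic silver salts could also start retro‑Michael exchange to the symmetrical dimers. The fallback sets out from 14 and comes back at 17, and it separates oxidation from bond formation. The Ag2O/TEMPO dehydrogenation is run without 11 in PhMe/MeOH, so that 16 is caught by methanol as the storable methoxymethyl ether F1. In a second, oxidant‑free operation, F1 and 11 are treated with catalytic BF3·OEt2 in CH2Cl2 at 0 °C. This releases 16 again in the presence of the nucleophile only.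

Step 3 comes next. The branched dichloride 6 is more hindered and goes to its ketene more readily, so oligomers and lactones may dominate. The fallback sets out from 5 and comes back at 8. The ring is made first by step 2, and the methyl group is added afterwards by enolate C‑alkylation (MeI 1.0 equiv, KOH, aqueous MeOH). Compound 8 is then separated from unreacted 5 and dimethylated material. No new compound is made.

Step 2 is third. O‑acylation to an enol lactone and hydrolysis of 4 can erode the yield. Any kinetic enol ether present in 2 ends up as a 6‑isopropyl‑4‑hydroxypyrone. The fallback sets out from 2 and comes back at 5, and it makes the two C–C bonds in separate operations. ZnCl2‑catalysed C‑acylation of 2 with methyl 3‑chloro‑3‑oxopropanoate, which has only one acylating end, gives methyl 4,4‑dimethyl‑3,5‑dioxohexanoate F2. The ring is then closed by a Dieckmann‑type condensation with the non‑nucleophilic base KOtBu (2.2 equiv, THF, 0→23 °C) followed by acid work‑up.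

**Further compounds**
F1 | step 6 | 2‑acetyl‑3,5‑dihydroxy‑4‑(methoxymethyl)‑6,6‑dimethylcyclohexa‑2,4‑dien‑1‑one | COCC1=C(O)C(C)(C)C(=O)C(C(C)=O)=C1O
F2 | step 2 | methyl 4,4‑dimethyl‑3,5‑dioxohexanoate | COC(=O)CC(=O)C(C)(C)C(C)=O
F0 | step 3 | none | none
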